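**Retrosynthetic overview**
- The target, (2S)-4',7-dihydroxyflavan-(4β→8)-(−)-epiafzelechin-(4β→8)-(−)-epiafzelechin, is reached by hydrogenolysis of its octabenzyl ether.
- Key disconnection: ring C of the upper flavan is cut at C2–C3 and at the C4–C8 interflavan bond in one retro-step. This leaves an aryl methyl mixed acetal with an ortho-vinyl group and a benzylated epiafzelechin-(4β→8)-epiafzelechin dimer. Forward, an aryloxy-oxocarbenium ion closes ring C by C2–C3 bond formation (Prins) and the C4 cation so formed is arylated by C8 of the dimer.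
- Enabling feature: C4 of the upper ring C is benzylic to ring A, para to the C7 oxygen and ortho to the ring oxygen O1, and C2 carries both O1 and the para-oxygenated ring B, so each end of the C2–C3 bond can hold a stabilised cation.
- The dimer comes from (−)-epiafzelechin (benzylation, C4 oxidation, Friedel–Crafts coupling); the acetal comes from 4-(benzyloxy)benzaldehyde and 4-(benzyloxy)-2-hydroxybenzaldehyde (chloro ether O-alkylation, Wittig).
- Ring order: the rings of both epiafzelechin units are bought in with the chiral pool; ring C of the upper flavan is the only ring made (step 7).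

Key step: step 7

Remark: (−)-epiafzelechin, the (2R,3R)-flavan-3-ol, is assumed to be bought as the isolated natural product.
Remark: for the acid of step 7 the antipode that leads into the (2S) series is to be fixed in a first small-scale run, the two possible products being diastereomers.

**Step 1**
Reactants: 1 4-(benzyloxy)benzaldehyde
Product: 2 1-(benzyloxy)-4-(dimethoxymethyl)benzene
Conditions: HC(OMe)3 (3 equiv), p-TsOH·H2O (1 mol %), MeOH, rt; then Et3N
Reagents that add atoms: trimethyl orthoformate, COC(OC)OC; methanol, CO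
Why: Acid-catalysed acetalization, with the orthoformate as water scavenger, should drive the aldehyde fully to the dimethyl acetal while the benzyl ether stays inert.

**Step 2**
Reactants: 2 1-(benzyloxy)-4-(dimethoxymethyl)benzene; 3 4-(benzyloxy)-2-hydroxybenzaldehyde
Product: 5 4-(benzyloxy)-2-{[4-(benzyloxy)phenyl](methoxy)methoxy}benzaldehyde, via alpha-chloro ether 4 (not isolated)
Conditions: AcCl (1.1 equiv), CH2Cl2, 0 °C to rt, volatiles removed; then 3, iPr2NEt (1.5 equiv), CH2Cl2, −40 °C to 0 °C
Reagents that add atoms: acetyl chloride, CC(Cl)=O (its chlorine is carried by intermediate 4 only)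
Why: Acetyl chloride should convert the electron-rich dimethyl acetal into the alpha-chloro ether (acetal to chloro ether exchange), and the phenoxide of 3, whose ring is deactivated towards C-alkylation by the formyl group, should displace chloride in an SN1-type O-alkylation to give the mixed aryl methyl acetal, whose racemic acetal carbon is of no consequence because it is ionised in step 7.

**Step 3**
Reactants: 5 4-(benzyloxy)-2-{[4-(benzyloxy)phenyl](methoxy)methoxy}benzaldehyde
Product: 6 4-(benzyloxy)-2-{[4-(benzyloxy)phenyl](methoxy)methoxy}-1-ethenylbenzene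
Conditions: MePPh3Br (1.5 equiv), KOtBu (1.4 equiv), THF, 0 °C to rt; chromatography on Et3N-deactivated silica
Reagents that add atoms: methyltriphenylphosphonium bromide, C[P+](c1ccccc1)(c1ccccc1)c1ccccc1.[Br-]
Why: Wittig methylenation under basic conditions should turn the aldehyde into the styrene while the base-stable mixed acetal is untouched.

**Step 4**
Reactants: 7 (−)-epiafzelechin
Product: 8 5,7,4'-tri-O-benzyl-(−)-epiafzelechin
Conditions: BnBr (3.3 equiv), K2CO3 (3.5 equiv), DMF, 0 °C to rt, argon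
Reagents that add atoms: benzyl bromide, BrCc1ccccc1
Why: Williamson ether synthesis under a weak base should alkylate only the three phenols, since K2CO3 does not deprotonate the secondary C3 alcohol, and it leaves C2 and C3 untouched.

**Step 5**
Reactants: 8 5,7,4'-tri-O-benzyl-(−)-epiafzelechin
Product: 10 (2R,3R,4S)-5,7-bis(benzyloxy)-2-[4-(benzyloxy)phenyl]-4-(2-ethoxyethoxy)chroman-3-ol, via flavan-4-ylium hydroquinolate ion pair 9 (not isolated)
Conditions: DDQ (2 equiv), 2-ethoxyethanol (5 equiv), CH2Cl2, rt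
Reagents that add atoms: 2-ethoxyethanol, CCOCCO; DDQ (2,3-dichloro-5,6-dicyano-1,4-benzoquinone), N#CC1=C(C#N)C(=O)C(Cl)=C(Cl)C1=O (its atoms are carried by intermediate 9 only)
Why: DDQ should abstract hydride from C4, the benzylic position activated by the 5,7-dioxygenated ring A and O1 (oxidative benzylic alkoxylation), to give ion pair 9, and 2-ethoxyethanol should add to its cation from the beta face, anti to the C2 aryl and C3 hydroxyl groups, which sets C4 as S (3,4-trans) while the hydroquinolate takes up the proton.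

**Step 6**
Reactants: 10 (2R,3R,4S)-5,7-bis(benzyloxy)-2-[4-(benzyloxy)phenyl]-4-(2-ethoxyethoxy)chroman-3-ol; 8 5,7,4'-tri-O-benzyl-(−)-epiafzelechin
Product: 12 5,7,4'-tri-O-benzylepiafzelechin-(4β→8)-5,7,4'-tri-O-benzylepiafzelechin, via epiafzelechin C4 cation 11 (not isolated)
Conditions: Me3SiOTf (0.5 equiv), 8 (4 equiv, excess recovered), CH2Cl2, −78 °C; Et3N quench
Reagents that add atoms: none
Why: Lewis-acid ionisation of the C4 ether should set free the C4 cation 11, which alkylates C8, the most nucleophilic position of the excess nucleophile 8, in a Friedel–Crafts reaction from the beta face (anti to the cis C2 aryl and C3 hydroxyl groups) and so sets the 4β→8 bond, while the excess of 8 suppresses chain growth.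

**Step 7**
Reactants: 6 4-(benzyloxy)-2-{[4-(benzyloxy)phenyl](methoxy)methoxy}-1-ethenylbenzene; 12 5,7,4'-tri-O-benzylepiafzelechin-(4β→8)-5,7,4'-tri-O-benzylepiafzelechin
Product: 15 (2S,4R)-4',7-bis(benzyloxy)flavan-(4β→8)-5,7,4'-tri-O-benzylepiafzelechin-(4β→8)-5,7,4'-tri-O-benzylepiafzelechin, via oxocarbenium ion 13 (not isolated), via flavan-4-ylium ion 14 (not isolated)
Conditions: confined imidodiphosphorimidate acid [(3,3'-Ar2-1,1'-binaphthalene-2,2'-diyldioxy)P(=NSO2CF3)]2NH, Ar = 3,5-(CF3)2C6H3 (5 mol %, single enantiomer of the sense that gives (2S)-14), 5 Å MS, CH2Cl2, −60 °C to −30 °C, 6 (1.5 equiv) added slowly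
Reagents that add atoms: none
Why: Proposed new method: the acid should ionise mixed acetal 6 (loss of methanol) to the aryloxy-oxocarbenium ion 13, whose ortho-vinyl group attacks the oxocarbenium carbon and forms the C2–C3 bond, and the resulting 2,4-dioxygenated benzylic cation 14 should then be captured at C8 of the upper unit of 12 in a Friedel–Crafts alkylation that returns the proton to the catalyst. The closest known reaction types are the Prins cyclization/Friedel–Crafts cascade of homoallylic alcohols with aldehydes and arenes, the oxa-Povarov reaction of aryl oxocarbenium ions with styrenes, and confined-acid-catalysed asymmetric Prins cyclizations; new is an aryl mixed acetal that carries its own vinyl group, with an arene as terminating nucleophile under chiral-anion control. Ring C closes in a 6-endo-trig cationic mode, preferred over 5-exo because only the endo path places the charge at C4, benzylic to ring A, para to the C7 benzyloxy group and ortho to O1. C2 is set in the ring closure by the chiral counteranion, which shields one face of the oxocarbenium ion, and C4 is set by C2, because the arene adds pseudo-axially to the half-chair cation 14 on the face anti to the pseudo-equatorial C2 aryl group, which should give the 2,4-trans flavan. The step needs site selectivity for C8 of the upper unit of 12, which lies between O1 and one benzyloxy group and is less hindered than the C6 positions between two benzyloxy groups, and it needs ring closure to outrun intermolecular capture of 13, which slow addition of 6 at low temperature should secure. Capture of either cation by methanol or by the free C3 hydroxyl groups is reversible under the acid whereas C-arylation is not, and any (2R,4S) diastereomer that escapes catalyst control is removed by chromatography because 12 is a single enantiomer.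

**Step 8**
Reactants: 15 (2S,4R)-4',7-bis(benzyloxy)flavan-(4β→8)-5,7,4'-tri-O-benzylepiafzelechin-(4β→8)-5,7,4'-tri-O-benzylepiafzelechin
Product: 16 (2S,4R)-4',7-dihydroxyflavan-(4β→8)-(−)-epiafzelechin-(4β→8)-(−)-epiafzelechin (CNP0257624.1)
Conditions: H2 (1 atm), Pd(OH)2 on carbon, THF/MeOH/H2O, rt
Reagents that add atoms: none
Why: Hydrogenolysis of the eight benzyl ethers under neutral conditions should free all phenols without touching the C2–O1 ether bonds, the interflavan bonds or any stereocenter.

**Compound list**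
1 | 4-(benzyloxy)benzaldehyde | O=Cc1ccc(OCc2ccccc2)cc1 | starting material
2 | 1-(benzyloxy)-4-(dimethoxymethyl)benzene | COC(OC)c1ccc(OCc2ccccc2)cc1 | intermediate
3 | 4-(benzyloxy)-2-hydroxybenzaldehyde | O=Cc1ccc(OCc2ccccc2)cc1O | starting material
4 | 1-(benzyloxy)-4-[chloro(methoxy)methyl]benzene (racemic alpha-chloro ether, not isolated) | COC(Cl)c1ccc(OCc2ccccc2)cc1 | intermediate
5 | 4-(benzyloxy)-2-{[4-(benzyloxy)phenyl](methoxy)methoxy}benzaldehyde (racemic at the acetal carbon) | O=Cc1ccc(OCc2ccccc2)cc1OC(OC)c1ccc(OCc2ccccc2)cc1 | intermediate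
6 | 4-(benzyloxy)-2-{[4-(benzyloxy)phenyl](methoxy)methoxy}-1-ethenylbenzene (racemic at the acetal carbon) | C=Cc1ccc(OCc2ccccc2)cc1OC(OC)c1ccc(OCc2ccccc2)cc1 | intermediate
7 | (−)-epiafzelechin, (2R,3R)-2-(4-hydroxyphenyl)chromane-3,5,7-triol | Oc1cc(O)c2c(c1)O[C@H](c1ccc(O)cc1)[C@H](O)C2 | starting material
8 | 5,7,4'-tri-O-benzyl-(−)-epiafzelechin, (2R,3R)-5,7-bis(benzyloxy)-2-[4-(benzyloxy)phenyl]chroman-3-ol | c1c(OCc5ccccc5)cc(OCc5ccccc5)c2c1O[C@H](c1ccc(OCc5ccccc5)cc1)[C@H](O)C2 | intermediate
9 | (2R,3R)-5,7-bis(benzyloxy)-2-[4-(benzyloxy)phenyl]-3-hydroxychroman-4-ylium 2,3-dichloro-5,6-dicyano-4-hydroxyphenolate (ion pair from hydride transfer to DDQ, not isolated) | c1c(OCc5ccccc5)cc(OCc5ccccc5)c2c1O[C@H](c1ccc(OCc5ccccc5)cc1)[C@H](O)[CH+]2.[O-]c1c(Cl)c(Cl)c(O)c(C#N)c1C#N | intermediate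
10 | (2R,3R,4S)-5,7-bis(benzyloxy)-2-[4-(benzyloxy)phenyl]-4-(2-ethoxyethoxy)chroman-3-ol (4β ether) | c1c(OCc5ccccc5)cc(OCc5ccccc5)c2c1O[C@H](c1ccc(OCc5ccccc5)cc1)[C@H](O)[C@H]2OCCOCC | intermediate
11 | (2R,3R)-5,7-bis(benzyloxy)-2-[4-(benzyloxy)phenyl]-3-hydroxychroman-4-ylium (C4 cation set free from ether 10 by Me3SiOTf, not isolated) | c1c(OCc5ccccc5)cc(OCc5ccccc5)c2c1O[C@H](c1ccc(OCc5ccccc5)cc1)[C@H](O)[CH+]2 | intermediate
12 | 5,7,4'-tri-O-benzylepiafzelechin-(4β→8)-5,7,4'-tri-O-benzylepiafzelechin, (2R,3R,4R) in the upper unit and (2R,3R) in the lower unit | c1c(OCc5ccccc5)cc(OCc5ccccc5)c2c1O[C@H](c1ccc(OCc5ccccc5)cc1)[C@H](O)[C@H]2c1c(OCc5ccccc5)cc(OCc5ccccc5)c2c1O[C@H](c1ccc(OCc5ccccc5)cc1)[C@H](O)C2 | intermediate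
13 | [5-(benzyloxy)-2-ethenylphenyl][4-(benzyloxy)benzylidene]oxonium (aryloxy-oxocarbenium ion, not isolated) | C=Cc1ccc(OCc2ccccc2)cc1[O+]=Cc1ccc(OCc2ccccc2)cc1 | intermediate
14 | (2S)-7-(benzyloxy)-2-[4-(benzyloxy)phenyl]chroman-4-ylium (not isolated) | c5ccccc5COc1ccc([C@@H]2C[CH+]c3ccc(OCc5ccccc5)cc3O2)cc1 | intermediate
15 | (2S,4R)-4',7-bis(benzyloxy)flavan-(4β→8)-5,7,4'-tri-O-benzylepiafzelechin-(4β→8)-5,7,4'-tri-O-benzylepiafzelechin, (2R,3R,4S) in the middle unit and (2R,3R) in the lower unit | c5ccccc5COc1ccc([C@@H]2C[C@@H](c3c(OCc5ccccc5)cc(OCc5ccccc5)c4c3O[C@H](c3ccc(OCc5ccccc5)cc3)[C@H](O)[C@H]4c3c(OCc5ccccc5)cc(OCc5ccccc5)c4c3O[C@H](c3ccc(OCc5ccccc5)cc3)[C@H](O)C4)c3ccc(OCc5ccccc5)cc3O2)cc1 | intermediate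
16 | (2R,3R,4S)-8-[(2S,4R)-7-hydroxy-2-(4-hydroxyphenyl)chroman-4-yl]-2-(4-hydroxyphenyl)-4-[(2R,3R)-3,5,7-trihydroxy-2-(4-hydroxyphenyl)chroman-8-yl]chromane-3,5,7-triol (CNP0257624.1) | Oc1ccc([C@@H]2C[C@@H](c3c(O)cc(O)c4c3O[C@H](c3ccc(O)cc3)[C@H](O)[C@H]4c3c(O)cc(O)c4c3O[C@H](c3ccc(O)cc3)[C@H](O)C4)c3ccc(O)cc3O2)cc1 | target

**Step count and risks**
Total steps: 8. Longest linear sequence: 5 steps (steps 4, 5, 6, 7, 8; the acetal branch, steps 1, 2, 3, 7, 8, is equally long).

Steps most likely to fail:

Step 7 (proposed method). The ring closure may proceed with poor enantiofacial control, oxocarbenium ion 13 may be intercepted by 12 before it cyclises, or the acid may cleave an interflavan bond of 12 or 15. Fallback by known chemistry, setting out from 1 and 12 and coming back at 15: Claisen–Schmidt condensation of 1 with commercial 1-[4-(benzyloxy)-2-hydroxyphenyl]ethanone (KOH, EtOH, rt) would give the chalcone (E)-1-[4-(benzyloxy)-2-hydroxyphenyl]-3-[4-(benzyloxy)phenyl]prop-2-en-1-one F1. Oxa-Michael ring closure (NaOAc, EtOH, reflux) would give racemic 7-(benzyloxy)-2-[4-(benzyloxy)phenyl]chroman-4-one F2. Asymmetric transfer hydrogenation run as a kinetic resolution (RuCl[(S,S)-TsDPEN](p-cymene), HCO2H/Et3N, EtOAc, rt, with the catalyst antipode that reduces the (2S) ketone faster) would give the cis alcohol (2S,4S)-7-(benzyloxy)-2-[4-(benzyloxy)phenyl]chroman-4-ol F3, separated from the unreduced (2R) ketone. F3 and 12 with Me3SiOTf in CH2Cl2 at −78 °C would then give 15 through the same cation 14 by Friedel–Crafts alkylation, the C2 stereocenter now coming from the resolution.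

Step 2. The alpha-chloro ether and the mixed acetal may ionise too early, with hydrolysis back to 1 and 3 during work-up or chromatography. Fallback, setting out from 3 and coming back at 5: O-alkylation of 3 with 4-(benzyloxy)benzyl chloride (K2CO3, DMF, rt) would give 4-(benzyloxy)-2-{[4-(benzyloxy)benzyl]oxy}benzaldehyde F4. DDQ in CH2Cl2/MeOH over 4 Å MS at 0 °C would then oxidise its 4-alkoxybenzylic CH2 by hydride abstraction, and capture of the oxocarbenium ion by methanol would give 5, so that no chloro ether is handled.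

Step 6. Chain growth beyond the dimer may occur, by self-condensation of 10 through its own C8 or by 12 competing with 8 as nucleophile. Fallback, setting out from 8 and coming back at 12: bromination of 8 at C8 (NBS, CH2Cl2, −78 °C) would give 8-bromo-5,7,4'-tri-O-benzyl-(−)-epiafzelechin F5. DDQ and 2-ethoxyethanol as in step 5 would give (2R,3R,4S)-5,7-bis(benzyloxy)-2-[4-(benzyloxy)phenyl]-8-bromo-4-(2-ethoxyethoxy)chroman-3-ol F6. Coupling of F6 with 8 (Me3SiOTf, CH2Cl2, −78 °C), in which the capped electrophile cannot condense with itself, would give 8-bromo-5,7,4'-tri-O-benzylepiafzelechin-(4β→8)-5,7,4'-tri-O-benzylepiafzelechin F7. Bromine–lithium exchange (n-BuLi in excess, THF, −78 °C) and protonation with MeOH would give 12.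

**Further compounds**
F1 | step 7 | (E)-1-[4-(benzyloxy)-2-hydroxyphenyl]-3-[4-(benzyloxy)phenyl]prop-2-en-1-one | O=C(/C=C/c1ccc(OCc2ccccc2)cc1)c1ccc(OCc2ccccc2)cc1O
F2 | step 7 | racemic 7-(benzyloxy)-2-[4-(benzyloxy)phenyl]chroman-4-one | O=C1CC(c2ccc(OCc3ccccc3)cc2)Oc2cc(OCc3ccccc3)ccc21
F3 | step 7 | (2S,4S)-7-(benzyloxy)-2-[4-(benzyloxy)phenyl]chroman-4-ol | c5ccccc5COc1ccc([C@@H]2C[C@H](O)c3ccc(OCc5ccccc5)cc3O2)cc1
F4 | step 2 | 4-(benzyloxy)-2-{[4-(benzyloxy)benzyl]oxy}benzaldehyde | O=Cc1ccc(OCc2ccccc2)cc1OCc1ccc(OCc2ccccc2)cc1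
F5 | step 6 | 8-bromo-5,7,4'-tri-O-benzyl-(−)-epiafzelechin, (2R,3R)-5,7-bis(benzyloxy)-2-[4-(benzyloxy)phenyl]-8-bromochroman-3-ol | Brc1c(OCc5ccccc5)cc(OCc5ccccc5)c2c1O[C@H](c1ccc(OCc5ccccc5)cc1)[C@H](O)C2
F6 | step 6 | (2R,3R,4S)-5,7-bis(benzyloxy)-2-[4-(benzyloxy)phenyl]-8-bromo-4-(2-ethoxyethoxy)chroman-3-ol | Brc1c(OCc5ccccc5)cc(OCc5ccccc5)c2c1O[C@H](c1ccc(OCc5ccccc5)cc1)[C@H](O)[C@H]2OCCOCC
F7 | step 6 | 8-bromo-5,7,4'-tri-O-benzylepiafzelechin-(4β→8)-5,7,4'-tri-O-benzylepiafzelechin | Brc1c(OCc5ccccc5)cc(OCc5ccccc5)c2c1O[C@H](c1ccc(OCc5ccccc5)cc1)[C@H](O)[C@H]2c1c(OCc5ccccc5)cc(OCc5ccccc5)c2c1O[C@H](c1ccc(OCc5ccccc5)cc1)[C@H](O)C2
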